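**Strategy**

The trans-3,4-disubstituted tetrahydrofuran (O, C9, C8, C8′, C9′) is obtained by contraction, not cyclisation: C8, bonded to C7, C9 and C8′, corresponds to C3 of a 3-(aryl-hydroxymethyl)tetrahydropyran-4-one whose carbonyl carbon is expelled from the ring to become C7′. A D-proline anti-aldol of O-tosylvanillin with tetrahydropyran-4-one sets 7S and 8R. Photochemical Wolff rearrangement of the derived 5-diazo-4-ketone then forms the C8–C8′ bond with retention at C8, shrinks the ring and delivers C7′ as a methyl ester, equilibrated to trans. The precursor is the O-silylated aldol adduct carrying the diazo group on the unsubstituted α-carbon. Ester reduction, Felkin-controlled arylation (7′R) and deprotection complete the target.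

Key step: step 5

Remarks on the chemistry (assumptions):
- Lignan numbering is used; ring A is the aryl group on C7 (from vanillin), ring B the aryl group on C7′.
- The ring-A phenol is carried as a tosylate, not a mesylate. Both activate the aldehyde for the aldol, but the CH3 of a mesylate is acidic enough to be attacked by LiN(SiMe3)2 or ArMgBr and the ester then fragments; a tosylate has no such hydrogen.
- The ring-B phenol is silylated before the Grignard reagent is made, since a free phenol would quench it.
- All selectivities are expectations, not results.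

**Route**

Step 1
Reactants: 1 vanillin
Product: 2 4-formyl-2-methoxyphenyl 4-methylbenzenesulfonate (O-tosylvanillin)
Conditions: TsCl, Et3N, DMAP (cat.), CH2Cl2, 0 °C → rt
Reagents that add atoms: p-toluenesulfonyl chloride, Cc1ccc(cc1)S(=O)(=O)Cl
Why: Sulfonylation of the phenol (nucleophilic substitution at sulfur) is fast and chemoselective, and the electron-withdrawing, base-robust tosylate makes the aldehyde electrophilic enough for enamine catalysis while later suppressing benzylic ionisation at C7.

Step 2
Reactants: 2 O-tosylvanillin; 3 tetrahydro-4H-pyran-4-one (excess)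
Product: 5 (3R)-3-{(S)-hydroxy[3-methoxy-4-(tosyloxy)phenyl]methyl}tetrahydro-4H-pyran-4-one (anti aldol; 7S,8R)
Conditions: D-proline (4, 30 mol %), DMSO, H2O (trace), rt
Reagents that add atoms: none
Why: In this proline-catalysed direct aldol reaction the enamine of the ketone adds to the aldehyde through a chair-like transition state bridged by the carboxylic acid, which should give mainly the anti adduct, and the D-catalyst (mirror image of the natural amino acid) selects the enantiomer with the S carbinol and the 3R ring carbon.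

Step 3
Reactants: 5 anti aldol adduct
Product: 6 (3R)-3-{(S)-(tert-butyldimethylsilyloxy)[3-methoxy-4-(tosyloxy)phenyl]methyl}tetrahydro-4H-pyran-4-one
Conditions: TBSOTf, 2,6-lutidine, CH2Cl2, −78 → 0 °C
Reagents that add atoms: tert-butyldimethylsilyl trifluoromethanesulfonate, CC(C)(C)[Si](C)(C)OS(=O)(=O)C(F)(F)F
Why: O-Silylation with a silyl triflate and a hindered base touches no stereocentre and blocks retro-aldol, dehydration and, later, lactonisation of the carbinol onto the new ester.

Step 4
Reactants: 6 silylated ketone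
Product: 8 (3R)-3-{(S)-(tert-butyldimethylsilyloxy)[3-methoxy-4-(tosyloxy)phenyl]methyl}-5-diazotetrahydro-4H-pyran-4-one, via trifluoroacetyl ketone 7 (not isolated)
Conditions: LiN(SiMe3)2, THF, −78 °C; CF3CO2CH2CF3, −78 °C; cold 5 % HCl work-up; crude 7 then 4-AcNHC6H4SO2N3, Et3N, H2O (1 equiv), MeCN, rt
Reagents that add atoms: 4-acetamidobenzenesulfonyl azide, CC(=O)Nc1ccc(cc1)S(=O)(=O)N=[N+]=[N-] (supplies the two diazo nitrogens; the CF3CO group of 7 comes from 2,2,2-trifluoroethyl trifluoroacetate, FC(F)(F)C(=O)OCC(F)(F)F, and is lost again)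
Why: This detrifluoroacetylative (Regitz-type deacylative) diazo transfer relies on kinetic enolisation at the unhindered C5 methylene and not at the tertiary C3, so that the trifluoroacetyl group activates only that carbon and is expelled onto the sulfonamide nitrogen; C3 has a single hydrogen, so no regioisomeric diazo compound can form.

Step 5
Reactants: 8 diazoketone
Product: 11 methyl (3R,4R)-4-{(S)-(tert-butyldimethylsilyloxy)[3-methoxy-4-(tosyloxy)phenyl]methyl}tetrahydrofuran-3-carboxylate (trans), via ketene 9 (not isolated), via cis ester 10 (not isolated)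
Conditions: hν (medium-pressure Hg lamp, Pyrex, λ > 300 nm), degassed MeOH, 0–20 °C; then NaOMe (0.3 equiv), MeOH, rt
Reagents that add atoms: methanol, CO
Why: Light absorbed by the diazoketone, which the ring holds in the s-cis geometry, expels N2 while the C8–C(ketone) bond shifts to the diazo carbon, so that the new C8–C8′ bond and ketene 9 form in one concerted event; methanol adds to the ketene and catalytic NaOMe then epimerises the ester α-carbon. The closest known reaction type is the photochemical Wolff ring contraction of cyclic α-diazoketones, applied here to a tetrahydropyranone. The tetrahydrofuran ring (O, C9, C8, C8′, C9′) is closed by contraction through a 1,2-alkyl shift that excises the carbonyl carbon, not by a cyclisation, so no Baldwin ring-closure mode is involved. C8 migrates with retention, which carries 7S and 8R through untouched, and the new C8′ centre is fixed under thermodynamic control, the ester settling trans to the bulky silyloxybenzyl group (8′R). The step needs the rearrangement to win over O–H insertion into methanol and over 1,2-hydride shift from the C9′ methylene, and the enforced s-cis alignment together with direct irradiation without a metal catalyst favours the concerted shift. The silyl ether prevents retro-aldol and lactonisation, and the tosylate neither absorbs above 300 nm nor offers an acidic hydrogen to the methoxide.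

Step 6
Reactants: 11 trans ester
Product: 12 (3R,4R)-4-{(S)-(tert-butyldimethylsilyloxy)[3-methoxy-4-(tosyloxy)phenyl]methyl}tetrahydrofuran-3-carbaldehyde
Conditions: i-Bu2AlH (1.1 equiv), CH2Cl2, −78 °C; MeOH at −78 °C, then aq KNaC4H4O6 (potassium sodium tartrate)
Reagents that add atoms: none
Why: In this partial ester reduction the aluminium hemiacetal, held by coordination to the ring oxygen, should persist at −78 °C until the cold quench, and the trans aldehyde is also the thermodynamic epimer, so C8′ is not at risk.

Step 7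
Reactants: 13 4-bromo-2-methoxyphenol
Product: 14 (4-bromo-2-methoxyphenoxy)(tert-butyl)dimethylsilane
Conditions: TBSCl, imidazole, DMF, rt
Reagents that add atoms: tert-butyldimethylsilyl chloride, CC(C)(C)[Si](C)(C)Cl
Why: Imidazole-promoted silylation masks the acidic phenol, which would otherwise destroy the Grignard reagent, with a group that is removed together with the C7 silyl ether.

Step 8
Reactants: 12 aldehyde; 14 silylated aryl bromide
Product: 16 4-{(S)-(tert-butyldimethylsilyloxy)[(3R,4R)-4-{(R)-[4-(tert-butyldimethylsilyloxy)-3-methoxyphenyl](hydroxy)methyl}tetrahydrofuran-3-yl]methyl}-2-methoxyphenyl 4-methylbenzenesulfonate, via arylmagnesium bromide 15 (not isolated)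
Conditions: 14, Mg, I2 (cat.), THF, 45 °C; then 12, THF, −78 → −30 °C; aq NH4Cl
Reagents that add atoms: none
Why: In this Grignard addition under Felkin–Anh control the C8′–C8 bond (to the ring carbon carrying the bulky silyloxybenzyl group) lies anti to the incoming aryl group, which passes the C8′ hydrogen and should give the 7′R carbinol; a magnesium chelate between the carbonyl and ring oxygens would expose the same face.

Step 9
Reactants: 16 bis-silyl ether
Product: 17 4-{(S)-hydroxy[(3R,4R)-4-{(R)-hydroxy(4-hydroxy-3-methoxyphenyl)methyl}tetrahydrofuran-3-yl]methyl}-2-methoxyphenyl 4-methylbenzenesulfonate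
Conditions: Bu4NF (3 equiv), AcOH (3 equiv), THF, 0 °C → rt
Reagents that add atoms: none
Why: Fluoride-induced desilylation (driven by Si–F bond formation) cleaves the alkyl and the aryl silyl ether, and acetic acid buffering keeps the medium near neutral so that the p-hydroxybenzylic carbinol on ring B is not ionised and the tosylate is untouched.

Step 10
Reactants: 17 mono-tosylate
Product: 18 (S)-(4-hydroxy-3-methoxyphenyl){(3R,4R)-4-[(R)-hydroxy(4-hydroxy-3-methoxyphenyl)methyl]tetrahydrofuran-3-yl}methanol (target; 7S,8R,8′R,7′R)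
Conditions: Mg (turnings, excess), MeOH/THF, rt; aq NH4Cl to pH 7
Reagents that add atoms: none
Why: Reductive S–O cleavage of the aryl sulfonate by electron transfer from magnesium in methanol should release the ring-A phenol at room temperature without acid, conditions under which the two p-hydroxybenzylic carbinols keep their configuration.

**Compound list**

1 | vanillin (4-hydroxy-3-methoxybenzaldehyde) | COc1cc(C=O)ccc1O | starting material
2 | 4-formyl-2-methoxyphenyl 4-methylbenzenesulfonate | COc1cc(C=O)ccc1OS(=O)(=O)c1ccc(C)cc1 | intermediate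
3 | tetrahydro-4H-pyran-4-one | O=C1CCOCC1 | starting material
4 | D-proline ((R)-pyrrolidine-2-carboxylic acid, catalyst) | OC(=O)[C@H]1CCCN1 | starting material
5 | (3R)-3-{(S)-hydroxy[3-methoxy-4-(tosyloxy)phenyl]methyl}tetrahydro-4H-pyran-4-one | COc1cc([C@@H](O)[C@H]2COCCC2=O)ccc1OS(=O)(=O)c1ccc(C)cc1 | intermediate
6 | (3R)-3-{(S)-(tert-butyldimethylsilyloxy)[3-methoxy-4-(tosyloxy)phenyl]methyl}tetrahydro-4H-pyran-4-one | COc1cc([C@@H](O[Si](C)(C)C(C)(C)C)[C@H]2COCCC2=O)ccc1OS(=O)(=O)c1ccc(C)cc1 | intermediate
7 | (3R)-3-{(S)-(tert-butyldimethylsilyloxy)[3-methoxy-4-(tosyloxy)phenyl]methyl}-5-(trifluoroacetyl)tetrahydro-4H-pyran-4-one (C5 unassigned, largely enolised) | COc1cc([C@@H](O[Si](C)(C)C(C)(C)C)[C@H]2COCC(C(=O)C(F)(F)F)C2=O)ccc1OS(=O)(=O)c1ccc(C)cc1 | intermediate (not isolated)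
8 | (3R)-3-{(S)-(tert-butyldimethylsilyloxy)[3-methoxy-4-(tosyloxy)phenyl]methyl}-5-diazotetrahydro-4H-pyran-4-one | COc1cc([C@@H](O[Si](C)(C)C(C)(C)C)[C@H]2COCC(=[N+]=[N-])C2=O)ccc1OS(=O)(=O)c1ccc(C)cc1 | intermediate (key-step precursor)
9 | (4R)-4-{(S)-(tert-butyldimethylsilyloxy)[3-methoxy-4-(tosyloxy)phenyl]methyl}-3-(oxomethylidene)tetrahydrofuran (ketene) | COc1cc([C@@H](O[Si](C)(C)C(C)(C)C)[C@H]2COCC2=C=O)ccc1OS(=O)(=O)c1ccc(C)cc1 | intermediate (not isolated)
10 | methyl (3S,4R)-4-{(S)-(tert-butyldimethylsilyloxy)[3-methoxy-4-(tosyloxy)phenyl]methyl}tetrahydrofuran-3-carboxylate (cis; C8′ epimer) | COc1cc([C@@H](O[Si](C)(C)C(C)(C)C)[C@H]2COC[C@H]2C(=O)OC)ccc1OS(=O)(=O)c1ccc(C)cc1 | intermediate (not isolated)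
11 | methyl (3R,4R)-4-{(S)-(tert-butyldimethylsilyloxy)[3-methoxy-4-(tosyloxy)phenyl]methyl}tetrahydrofuran-3-carboxylate (trans) | COc1cc([C@@H](O[Si](C)(C)C(C)(C)C)[C@H]2COC[C@@H]2C(=O)OC)ccc1OS(=O)(=O)c1ccc(C)cc1 | intermediate (key-step product)
12 | (3R,4R)-4-{(S)-(tert-butyldimethylsilyloxy)[3-methoxy-4-(tosyloxy)phenyl]methyl}tetrahydrofuran-3-carbaldehyde | COc1cc([C@@H](O[Si](C)(C)C(C)(C)C)[C@H]2COC[C@@H]2C=O)ccc1OS(=O)(=O)c1ccc(C)cc1 | intermediate
13 | 4-bromo-2-methoxyphenol | COc1cc(Br)ccc1O | starting material
14 | (4-bromo-2-methoxyphenoxy)(tert-butyl)dimethylsilane | COc1cc(Br)ccc1O[Si](C)(C)C(C)(C)C | intermediate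
15 | [4-(tert-butyldimethylsilyloxy)-3-methoxyphenyl]magnesium bromide | COc1cc([Mg]Br)ccc1O[Si](C)(C)C(C)(C)C | intermediate (not isolated)
16 | 4-{(S)-(tert-butyldimethylsilyloxy)[(3R,4R)-4-{(R)-[4-(tert-butyldimethylsilyloxy)-3-methoxyphenyl](hydroxy)methyl}tetrahydrofuran-3-yl]methyl}-2-methoxyphenyl 4-methylbenzenesulfonate | COc1cc([C@@H](O[Si](C)(C)C(C)(C)C)[C@H]2COC[C@@H]2[C@@H](O)c2ccc(O[Si](C)(C)C(C)(C)C)c(OC)c2)ccc1OS(=O)(=O)c1ccc(C)cc1 | intermediate
17 | 4-{(S)-hydroxy[(3R,4R)-4-{(R)-hydroxy(4-hydroxy-3-methoxyphenyl)methyl}tetrahydrofuran-3-yl]methyl}-2-methoxyphenyl 4-methylbenzenesulfonate | COc1cc([C@@H](O)[C@H]2COC[C@@H]2[C@@H](O)c2ccc(O)c(OC)c2)ccc1OS(=O)(=O)c1ccc(C)cc1 | intermediate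
18 | (S)-(4-hydroxy-3-methoxyphenyl){(3R,4R)-4-[(R)-hydroxy(4-hydroxy-3-methoxyphenyl)methyl]tetrahydrofuran-3-yl}methanol | COc1cc([C@@H](O)[C@H]2COC[C@@H]2[C@@H](O)c2ccc(O)c(OC)c2)ccc1O | target

**Step count**

Total step count: 10. Longest linear sequence: 9 steps (steps 1–6 and 8–10, from vanillin).

**Steps most likely to fail**

Step 5 (key step). The excited diazoketone may leak into carbene chemistry, namely O–H insertion into methanol or 1,2-hydride shift from the C9′ methylene to an enone, so that little ketene forms. The fallback sets out from ketone 6 and returns at aldehyde 12; it contracts the ring by an epoxide rearrangement and involves no diazo compound. Kinetic enolate triflation (LiN(SiMe3)2, PhNTf2, THF, −78 °C) should give the enol triflate F1. Formate reduction (Pd(OAc)2, PPh3, HCO2H, n-Bu3N, DMF, 60 °C) should give the 3,6-dihydro-2H-pyran F2, and mCPBA/NaHCO3 in CH2Cl2 the epoxide F3. MgBr2·OEt2 in toluene should then induce a Meinwald-type semipinacol shift of a ring bond to give the ring-contracted aldehyde. Either ring bond that migrates leads to the same 4-substituted tetrahydrofuran-3-carbaldehyde constitution with C8 unchanged. Any cis aldehyde F4 formed is equilibrated with DBU to the trans aldehyde 12.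

Step 8. Facial selectivity at the aldehyde may be poor, because the two ring substituents on C8′ differ only moderately in size and the reagent is small and reactive. The fallback sets out from 16 as obtained together with its C7′ epimer and returns at 16. Dess–Martin oxidation of the mixture should give the aryl ketone F5. Corey–Bakshi–Shibata reduction with (S)-2-methyl-CBS-oxazaborolidine and BH3·SMe2 then sets C7′ under reagent control; with the aryl group acting as the larger substituent the 7′R alcohol 16 is expected.

Step 6. Over-reduction may occur if the aluminium hemiacetal collapses before the quench, since the liberated aldehyde is reduced faster than the ester. The fallback sets out from ester 11 and returns at aldehyde 12. Exhaustive reduction with LiBH4 (THF, MeOH cat.) should give the primary alcohol F6, and Dess–Martin oxidation (NaHCO3, CH2Cl2) then gives 12; neither reagent touches the tosylate or the silyl ether.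

**Further compounds**

F1 | step 5 | (3R)-3-{(S)-(tert-butyldimethylsilyloxy)[3-methoxy-4-(tosyloxy)phenyl]methyl}-3,6-dihydro-2H-pyran-4-yl trifluoromethanesulfonate | COc1cc([C@@H](O[Si](C)(C)C(C)(C)C)[C@H]2COCC=C2OS(=O)(=O)C(F)(F)F)ccc1OS(=O)(=O)c1ccc(C)cc1
F2 | step 5 | (3R)-3-{(S)-(tert-butyldimethylsilyloxy)[3-methoxy-4-(tosyloxy)phenyl]methyl}-3,6-dihydro-2H-pyran | COc1cc([C@@H](O[Si](C)(C)C(C)(C)C)[C@H]2COCC=C2)ccc1OS(=O)(=O)c1ccc(C)cc1
F3 | step 5 | 5-{(S)-(tert-butyldimethylsilyloxy)[3-methoxy-4-(tosyloxy)phenyl]methyl}-3,7-dioxabicyclo[4.1.0]heptane (ring CH configured as C8 of 6; epoxide face not defined) | COc1cc([C@@H](O[Si](C)(C)C(C)(C)C)[C@H]2COCC3OC23)ccc1OS(=O)(=O)c1ccc(C)cc1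
F4 | step 5 | (3S,4R)-4-{(S)-(tert-butyldimethylsilyloxy)[3-methoxy-4-(tosyloxy)phenyl]methyl}tetrahydrofuran-3-carbaldehyde (cis; C8′ epimer of 12) | COc1cc([C@@H](O[Si](C)(C)C(C)(C)C)[C@H]2COC[C@H]2C=O)ccc1OS(=O)(=O)c1ccc(C)cc1
F5 | step 8 | [(3R,4R)-4-{(S)-(tert-butyldimethylsilyloxy)[3-methoxy-4-(tosyloxy)phenyl]methyl}tetrahydrofuran-3-yl][4-(tert-butyldimethylsilyloxy)-3-methoxyphenyl]methanone | COc1cc([C@@H](O[Si](C)(C)C(C)(C)C)[C@H]2COC[C@@H]2C(=O)c2ccc(O[Si](C)(C)C(C)(C)C)c(OC)c2)ccc1OS(=O)(=O)c1ccc(C)cc1
F6 | step 6 | [(3S,4R)-4-{(S)-(tert-butyldimethylsilyloxy)[3-methoxy-4-(tosyloxy)phenyl]methyl}tetrahydrofuran-3-yl]methanol (trans) | COc1cc([C@@H](O[Si](C)(C)C(C)(C)C)[C@H]2COC[C@@H]2CO)ccc1OS(=O)(=O)c1ccc(C)cc1
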